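Assumption: the target SMILES has no stereocentre and no stereogenic double bond, so the compound is achiral and is made exactly as drawn; no enantiocontrol is needed.

**Retrosynthetic overview**
- 2-Phenylethyl docosanoate ⇐ hydrogenation of the 2,3-enoate ⇐ elimination from the β-mesyloxy ester ⇐ β-hydroxy ester.
- Key disconnection, C2–C3 of the acyl chain: intermolecular aldol addition of the lithium enolate of 2-phenylethyl acetate (C2 fragment, ester already in place) to icosanal (C20 fragment).
- Icosanal ⇐ oxidation of icosan-1-ol.
- No ring is formed; the benzene ring is bought with 2-phenylethyl acetate and carried through unchanged.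

**Route**

Step 1
Reactants: 1 icosan-1-ol
Product: 2 icosanal
Conditions: TEMPO (10 mol%), PhI(OAc)2 (1.1 equiv), CH2Cl2 (0.1 M), rt
Reagents that add atoms: none
Why: Oxoammonium-mediated TEMPO/PhI(OAc)2 oxidation stops cleanly at the aldehyde for a primary alcohol, and CH2Cl2 at rt keeps the waxy C20 substrate in solution.

Step 2
Reactants: 2 icosanal; 3 2-phenylethyl acetate
Product: 6 rac-2-phenylethyl 3-hydroxydocosanoate, via lithium enolate 4 (not isolated), via lithium aldolate 5 (not isolated)
Conditions: 3 (1.3 equiv), LDA (commercial solution, 1.25 equiv), THF, −78 °C, 30 min; then 2 in THF added dropwise, −78 → −40 °C; AcOH (1.4 equiv) in THF at −78 °C, then water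
Reagents that add atoms: none
Why: Kinetic deprotonation of the acetate CH3 gives the ester enolate, which adds to the aldehyde in a directed intermolecular aldol addition that forms C2–C3 of the C22 chain; the C3 carbinol is deliberately racemic because it is removed in steps 3–5.

Step 3
Reactants: 6 rac-2-phenylethyl 3-hydroxydocosanoate
Product: 7 rac-2-phenylethyl 3-(methylsulfonyloxy)docosanoate
Conditions: MsCl (1.5 equiv), Et3N (2.0 equiv), CH2Cl2, 0 °C, 30 min; crude taken on after aqueous wash
Reagents that add atoms: methanesulfonyl chloride, CS(=O)(=O)Cl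
Why: O-Sulfonylation (mesylation) of the secondary alcohol turns it into a good leaving group while the ester is untouched; any premature elimination only gives the product of step 4.

Step 4
Reactants: 7 rac-2-phenylethyl 3-(methylsulfonyloxy)docosanoate
Product: 8 2-phenylethyl (2E)-docos-2-enoate
Conditions: DBU (1.5 equiv), CH2Cl2, 0 °C → rt
Reagents that add atoms: none
Why: E1cB elimination — DBU removes the acidic α-proton and the β-mesylate is expelled to give the conjugated (E)-enoate, which erases the C3 stereocentre.

Step 5
Reactants: 8 2-phenylethyl (2E)-docos-2-enoate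
Product: 9 2-phenylethyl docosanoate
Conditions: H2 (1 atm), 10% Pd/C (5 mol%), EtOAc/THF, rt
Reagents that add atoms: none
Why: Heterogeneous catalytic hydrogenation saturates the conjugated C=C; the arene is inert at 1 atm and rt, and the ester C–O bond is homobenzylic, not benzylic, so it is not hydrogenolysed.

**Compound list**
1 | icosan-1-ol (1-eicosanol) | CCCCCCCCCCCCCCCCCCCCO | starting material
2 | icosanal | CCCCCCCCCCCCCCCCCCCC=O | intermediate
3 | 2-phenylethyl acetate | CC(=O)OCCc1ccccc1 | starting material
4 | lithium enolate of 2-phenylethyl acetate (formed in situ) | C=C([O-])OCCc1ccccc1.[Li+] | intermediate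
5 | lithium aldolate, lithium 1-oxo-1-(2-phenylethoxy)docosan-3-olate, racemic (formed in situ) | CCCCCCCCCCCCCCCCCCCC([O-])CC(=O)OCCc1ccccc1.[Li+] | intermediate
6 | rac-2-phenylethyl 3-hydroxydocosanoate | CCCCCCCCCCCCCCCCCCCC(O)CC(=O)OCCc1ccccc1 | intermediate
7 | rac-2-phenylethyl 3-(methylsulfonyloxy)docosanoate | CCCCCCCCCCCCCCCCCCCC(OS(C)(=O)=O)CC(=O)OCCc1ccccc1 | intermediate
8 | 2-phenylethyl (2E)-docos-2-enoate | CCCCCCCCCCCCCCCCCCC/C=C/C(=O)OCCc1ccccc1 | intermediate
9 | 2-phenylethyl docosanoate (phenylethyl n-docosanoate) | CCCCCCCCCCCCCCCCCCCCCC(=O)OCCc1ccccc1 | target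

**Summary**
Total step count: 5.
Longest linear sequence: 5 steps (1 → 2 → 6 → 7 → 8 → 9); 3 is a purchased partner that enters at step 2.

**Three steps most likely to fail, with fallbacks**

Step 2 (aldol). The risks are that the C20 aldehyde crystallises at −78 °C, that enolate 4 self-condenses, and that the aldolate reverts on warming. The fallback sets out from 2 and comes back at 8. Meldrum's acid is heated with 2-phenylethanol (toluene, 110 °C) to give mono-2-phenylethyl malonate F4. Aldehyde 2 and F4 (1.5 equiv) are then condensed in pyridine with catalytic piperidine at 90 °C (Doebner-type Knoevenagel condensation with decarboxylation). This gives 8 directly and skips 6 and 7. It runs warm, where 2 is fully dissolved, and any β,γ-unsaturated isomer converges to 9 in step 5.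

Step 1 (oxidation). The risks are incomplete conversion of the poorly soluble alcohol and loss of the waxy aldehyde 2 to autoxidation or oligomers on handling. The fallback sets out from 1 and comes back at 6, avoiding the aldehyde altogether. Alcohol 1 is oxidised fully with Jones reagent (acetone/THF, 0 °C → rt) to icosanoic acid F1. This is converted with (COCl)2 and catalytic DMF in CH2Cl2 to icosanoyl chloride F2. F2 is added at −78 °C to 2.2 equiv of enolate 4 (from 3 and LDA in THF) in a crossed Claisen-type acylation, giving 2-phenylethyl 3-oxodocosanoate F3 after AcOH quench. The ketone of F3 is reduced chemoselectively with NaBH4 (THF/EtOH, 0 °C) to 6.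

Step 4 (elimination). The risks are incomplete elimination, deconjugated isomers, or base-induced loss of the phenethyl ester. The fallback sets out from 6 and comes back at 9, replacing steps 3–5 by a radical deoxygenation. Alcohol 6 is heated with 1,1'-thiocarbonyldiimidazole and catalytic DMAP (1,2-dichloroethane, 60 °C) to give O-[1-oxo-1-(2-phenylethoxy)docosan-3-yl] 1H-imidazole-1-carbothioate F5. F5 is reduced with Bu3SnH and AIBN in toluene at 110 °C (Barton–McCombie deoxygenation) to 9.

**Further compounds**
F1 | step 1 | icosanoic acid | CCCCCCCCCCCCCCCCCCCC(=O)O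
F2 | step 1 | icosanoyl chloride | CCCCCCCCCCCCCCCCCCCC(=O)Cl
F3 | step 1 | 2-phenylethyl 3-oxodocosanoate | CCCCCCCCCCCCCCCCCCCC(=O)CC(=O)OCCc1ccccc1
F4 | step 2 | mono-2-phenylethyl malonate, 3-oxo-3-(2-phenylethoxy)propanoic acid | OC(=O)CC(=O)OCCc1ccccc1
F5 | step 4 | O-[1-oxo-1-(2-phenylethoxy)docosan-3-yl] 1H-imidazole-1-carbothioate (racemic) | CCCCCCCCCCCCCCCCCCCC(OC(=S)n1ccnc1)CC(=O)OCCc1ccccc1
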